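**Retrosynthetic overview**
- Structural feature: the flavonol carbonyl C4 sits on C4a, the benzo-ring carbon between C8a (which bears O1) and C5 (which bears flavan C4). Electrophilic acylation cannot select this carbon, but an iodine placed there next to a free phenol marks it exactly.
- The flavonol pyranone is the last ring formed. It is cut at C4a–C4, C4–C3 and O1–C2 into a flavan-4-yl o-iodophenol, carbon monoxide and 3,4-bis(benzyloxy)phenylacetylene. The 3-OH (C3 lithiation, borylation, oxidation) and global hydrogenolysis follow.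
- The flavan pyran is the first ring formed. O1–C2 comes from a Mitsunobu inversion, and C4–C4a from a 6-endo epoxy–arene Friedel–Crafts closure of a trans-aryloxirane.
- C3 and C4 come from an asymmetric chalcone epoxidation. C2 comes from a chelate-controlled ketone reduction followed by inversion, which gives the 2,3-cis-3,4-trans array.
- The iodinated ring comes from 3,4,5-trihydroxybenzaldehyde through its symmetric 4-O-benzyl ether, so the iodination has only one possible site.

Key step: step 15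

Remark on the chemistry: the flavan unit of the SMILES is read as (2R,3R,4S), which is 2,3-cis-3,4-trans. In the iodinated intermediates the same C4 geometry is labelled R, because iodine raises the CIP rank of the attached ring.

**Step 1**
Reactants: 1 3,4,5-trihydroxybenzaldehyde
Product: 2 4-(benzyloxy)-3,5-dihydroxybenzaldehyde
Conditions: BnBr (1.0 equiv), NaHCO3, NaI (cat.), DMF, 40 °C
Reagents that add atoms: benzyl bromide, BrCc1ccccc1
Why: The 4-OH, para to the formyl group, is by far the most acidic phenol, so a hydrogencarbonate base ionises only that site and the Williamson etherification should give the symmetric mono-ether.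

**Step 2**
Reactants: 2 4-(benzyloxy)-3,5-dihydroxybenzaldehyde
Product: 3 4-(benzyloxy)-3,5-dihydroxy-2-iodobenzaldehyde
Conditions: NIS (1.0 equiv), MeCN, 0 °C, dark
Reagents that add atoms: N-iodosuccinimide, O=C1CCC(=O)N1I
Why: This is an electrophilic aromatic iodination of a resorcinol-type ring whose two open positions (each ortho to one OH and para to the other) are equivalent by symmetry, so one equivalent of NIS can give only one mono-iodide.

**Step 3**
Reactants: 3 4-(benzyloxy)-3,5-dihydroxy-2-iodobenzaldehyde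
Product: 4 4-(benzyloxy)-2-iodo-3,5-bis(methoxymethoxy)benzaldehyde
Conditions: MOMCl, iPr2NEt, CH2Cl2, 0 °C → rt
Reagents that add atoms: chloromethyl methyl ether, COCCl
Why: MOM ether formation masks both phenols against the basic, peroxide and hydride steps ahead, and the groups can later be removed without touching benzyl ethers or the C–I bond.

**Step 4**
Reactants: 5 1-(3,4-dihydroxyphenyl)ethanone
Product: 6 1-[3,4-bis(benzyloxy)phenyl]ethanone
Conditions: BnBr, K2CO3, DMF, 60 °C
Reagents that add atoms: benzyl bromide, BrCc1ccccc1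
Why: Exhaustive Williamson benzylation of a catechol, in which carbonate is too weak to alkylate the ketone enolate.

**Step 5**
Reactants: 4 4-(benzyloxy)-2-iodo-3,5-bis(methoxymethoxy)benzaldehyde; 6 1-[3,4-bis(benzyloxy)phenyl]ethanone
Product: 7 (E)-chalcone with the 3,4-bis(benzyloxy)phenyl group on the carbonyl and the iodinated ring on the β-carbon
Conditions: KOH (aq.), EtOH–THF, rt
Reagents that add atoms: none
Why: Claisen–Schmidt condensation of a methyl ketone with a non-enolisable aldehyde, whose E1cB dehydration gives only the conjugated E-enone.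

**Step 6**
Reactants: 7 (E)-chalcone
Product: 8 trans-(αR,βS)-epoxy ketone
Conditions: poly-L-leucine, urea·H2O2, DBU, THF, rt
Reagents that add atoms: hydrogen peroxide (used as its urea adduct), OO
Why: In this Juliá–Colonna asymmetric Weitz–Scheffer epoxidation the helical L-polypeptide directs hydroperoxide addition to one enone face, which for chalcones gives the trans-(αR,βS)-oxirane and so sets flavan C3 and, ahead of its later inversion, C4.

**Step 7**
Reactants: 8 trans-(αR,βS)-epoxy ketone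
Product: 9 anti-epoxy alcohol with an (S)-carbinol centre
Conditions: Zn(BH4)2, Et2O–THF, −78 → −20 °C; aq. NH4Cl
Reagents that add atoms: none
Why: In this chelation-controlled reduction of an α,β-epoxy ketone, zinc ties the carbonyl and oxirane oxygens together and hydride enters from the face away from Cβ, which should give the anti (erythro) alcohol with an S carbinol carbon.

**Step 8**
Reactants: 10 2,3-dihydroxybenzaldehyde
Product: 11 2,3-bis(benzyloxy)benzaldehyde
Conditions: BnBr, K2CO3, DMF, 60 °C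
Reagents that add atoms: benzyl bromide, BrCc1ccccc1
Why: Exhaustive Williamson benzylation of both phenols.

**Step 9**
Reactants: 11 2,3-bis(benzyloxy)benzaldehyde
Product: 13 2,3-bis(benzyloxy)phenol, via aryl formate 12 (not isolated)
Conditions: mCPBA, CH2Cl2, rt; then K2CO3 (cat.), MeOH, rt
Reagents that add atoms: 3-chloroperbenzoic acid, O=C(OO)c1cccc(Cl)c1
Why: In this Baeyer–Villiger (Dakin-type) oxidation the electron-rich aryl group migrates to oxygen, and the resulting formate is removed by methanolysis.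

**Step 10**
Reactants: 9 anti-epoxy alcohol; 13 2,3-bis(benzyloxy)phenol
Product: 14 syn-aryloxy oxirane with an (R)-configured ether carbon
Conditions: PPh3, DIAD, toluene, 0 °C → rt
Reagents that add atoms: none
Why: Mitsunobu etherification is an SN2 displacement of the oxyphosphonium by the phenoxide, so it inverts the carbinol carbon (S to R) and sets flavan C2 syn to the oxirane oxygen, while the electron-withdrawing oxirane and the non-polar solvent hold back ionisation.

**Step 11**
Reactants: 14 syn-aryloxy oxirane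
Product: 15 (2R,3R,4R)-4-arylflavan-3-ol, 2,3-cis-3,4-trans
Conditions: BF3·OEt2 (20 mol %), CH2Cl2, −78 → −40 °C
Reagents that add atoms: none
Why: In this intramolecular Friedel–Crafts epoxy–arene cyclisation (6-endo-tet, known for trans-3-arylglycidyl aryl ethers) the activated oxirane opens at its benzylic carbon under rear-side attack by the ring carbon that is ortho to O1 and para to the 7-benzyloxy group, so C4 is inverted, the C3–O bond is kept and the 3,4-trans chroman results.

**Step 12**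
Reactants: 15 4-arylflavan-3-ol
Product: 16 3-O-benzyl ether of 15
Conditions: NaH, BnBr, n-Bu4NI (cat.), DMF, 0 °C → rt
Reagents that add atoms: benzyl bromide, BrCc1ccccc1
Why: Williamson benzylation of the secondary alkoxide is needed because a free 3-OH would trap the aroylpalladium of step 15 as a six-membered lactone.

**Step 13**
Reactants: 16 3-O-benzyl ether
Product: 17 flavan-4-yl iodoresorcinol (o-iodophenol; 2-benzyloxy-4-iodo-5-flavanylbenzene-1,3-diol)
Conditions: conc. HCl (cat.), MeOH–THF, 40 °C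
Reagents that add atoms: none
Why: Acid-catalysed acetal exchange removes both MOM groups, while the benzyl ethers are inert and the C4–aryl bond is safe because its ring carbon is meta to both new phenols.

**Step 14**
Reactants: 18 3,4-bis(benzyloxy)benzaldehyde
Product: 19 4-ethynyl-1,2-bis(benzyloxy)benzene
Conditions: dimethyl (1-diazo-2-oxopropyl)phosphonate, K2CO3, MeOH–THF, rt
Reagents that add atoms: dimethyl (1-diazo-2-oxopropyl)phosphonate, COP(=O)(OC)C(=[N+]=[N-])C(C)=O
Why: In the Ohira–Bestmann variant of the Seyferth–Gilbert homologation the diazophosphonate anion olefinates the aldehyde, and loss of N2 with a 1,2-hydrogen shift gives the terminal alkyne.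

**Step 15**
Reactants: 17 flavan-4-yl iodoresorcinol; 19 4-ethynyl-1,2-bis(benzyloxy)benzene; 20 carbon monoxide
Product: 23 7-hydroxy-5-(flavan-4-yl)flavone octabenzyl ether, via alkynone 21 (not isolated), via enaminone 22 (not isolated)
Conditions: PdCl2(dppf) (5 mol %), CO (10 bar), Et2NH–DMF, 100 °C
Reagents that add atoms: diethylamine, CCNCC (held only in intermediate 22 and released on ring closure)
Why: Pd(0) adds oxidatively to the C–I bond of 17, CO inserts to give the aroylpalladium iodide, and the acetylide drawn from 19 by Et2NH replaces iodide, so that reductive elimination delivers alkynone 21 with C4a–C4 and C4–C3 in place; this is the carbonylative Sonogashira coupling, and its telescoped closure is the known flavone synthesis from o-iodophenols, terminal alkynes and CO. Et2NH then adds to the ynone to give enaminone 22, whose β-carbon (the future C2) is attacked by the neighbouring phenol with loss of the amine, which makes O1–C2. The only ring formed, the pyranone, therefore closes in the 6-endo mode (6-endo-trig addition–elimination on 22, the equivalent of a 6-endo-dig oxa-Michael addition on 21). No stereocentre is created, and flavan C2, C3 and C4 have no acidic or ionisable handle in the weakly basic medium, so they pass unchanged (the C4 descriptor goes from R to S only because iodine leaves the ranking). Three selectivities are needed: the acylation site, fixed by the iodine on the carbon between the phenol and the flavanyl-bearing carbon; flavone against aurone (5-exo), secured by the secondary amine, which routes the ynone through 22 where only the β-carbon is electrophilic; and carbonylation against direct alkynylation to a benzofuran, favoured by copper-free conditions and CO pressure. The O3 benzyl ether keeps the aroylpalladium from lactonising, and the second phenol (the future 7-OH) is para to the acyl carbon and cannot reach the ynone.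

**Step 16**
Reactants: 23 7-hydroxyflavone octabenzyl ether
Product: 24 5-(flavan-4-yl)flavone nonabenzyl ether
Conditions: BnBr, K2CO3, DMF, rt
Reagents that add atoms: benzyl bromide, BrCc1ccccc1
Why: Williamson benzylation of the single, acidic 7-OH (vinylogous to the C4 carbonyl) removes the last protic site before the lithiation.

**Step 17**
Reactants: 24 flavone nonabenzyl ether
Product: 27 flavonol nonabenzyl ether (free 3-OH), via 3-lithioflavone 25 (not isolated), via 3-boronate 26 (not isolated)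
Conditions: LDA, THF, −78 °C; B(OMe)3, −78 → 0 °C; H2O2 (30 %), AcOH, 0 °C → rt
Reagents that add atoms: hydrogen peroxide, OO (oxygen of the 3-OH); trimethyl borate, COB(OC)OC (in 26 only); lithium diisopropylamide, CC(C)[N-]C(C)C.[Li+] (lithium of 25 only)
Why: In this known flavone-to-flavonol sequence of carbonyl-directed C3 lithiation, borylation and peroxide oxidation, the vinylic C3–H is the kinetically acidic site, whereas the flavan C4–H points in-plane toward the peri carbonyl and is not aligned with the π system for deprotonation.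

**Step 18**
Reactants: 27 flavonol nonabenzyl ether
Product: 28 target, CNP0395591.1
Conditions: H2 (1 atm), Pd(OH)2/C, THF–MeOH, rt, then handling under argon
Reagents that add atoms: none
Why: Catalytic hydrogenolysis cleaves all nine O-benzyl bonds under neutral conditions that are routinely tolerated by flavonol enones and flavan-3-ol stereocentres.

**Compound list**

| No. | Name | SMILES | Role |
|---|---|---|---|
| 1 | 3,4,5-trihydroxybenzaldehyde | O=Cc1cc(O)c(O)c(O)c1 | starting material |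
| 2 | 4-(benzyloxy)-3,5-dihydroxybenzaldehyde | O=Cc1cc(O)c(OCc2ccccc2)c(O)c1 | intermediate |
| 3 | 4-(benzyloxy)-3,5-dihydroxy-2-iodobenzaldehyde | O=Cc1cc(O)c(OCc2ccccc2)c(O)c1I | intermediate |
| 4 | 4-(benzyloxy)-2-iodo-3,5-bis(methoxymethoxy)benzaldehyde | O=Cc1cc(OCOC)c(OCc2ccccc2)c(OCOC)c1I | intermediate |
| 5 | 1-(3,4-dihydroxyphenyl)ethanone | CC(=O)c1ccc(O)c(O)c1 | starting material |
| 6 | 1-[3,4-bis(benzyloxy)phenyl]ethanone | CC(=O)c1ccc(OCc2ccccc2)c(OCc2ccccc2)c1 | intermediate |
| 7 | (E)-3-[4-(benzyloxy)-2-iodo-3,5-bis(methoxymethoxy)phenyl]-1-[3,4-bis(benzyloxy)phenyl]prop-2-en-1-one | O=C(/C=C/c1cc(OCOC)c(OCc2ccccc2)c(OCOC)c1I)c1ccc(OCc2ccccc2)c(OCc2ccccc2)c1 | intermediate |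
| 8 | [3,4-bis(benzyloxy)phenyl]{(2R,3S)-3-[4-(benzyloxy)-2-iodo-3,5-bis(methoxymethoxy)phenyl]oxiran-2-yl}methanone | O=C(c1ccc(OCc2ccccc2)c(OCc2ccccc2)c1)[C@@H]1O[C@H]1c1cc(OCOC)c(OCc2ccccc2)c(OCOC)c1I | intermediate |
| 9 | (S)-[3,4-bis(benzyloxy)phenyl]{(2S,3S)-3-[4-(benzyloxy)-2-iodo-3,5-bis(methoxymethoxy)phenyl]oxiran-2-yl}methanol (anti) | O[C@@H](c1ccc(OCc2ccccc2)c(OCc2ccccc2)c1)[C@@H]1O[C@H]1c1cc(OCOC)c(OCc2ccccc2)c(OCOC)c1I | intermediate |
| 10 | 2,3-dihydroxybenzaldehyde | O=Cc1cccc(O)c1O | starting material |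
| 11 | 2,3-bis(benzyloxy)benzaldehyde | O=Cc1cccc(OCc2ccccc2)c1OCc1ccccc1 | intermediate |
| 12 | 2,3-bis(benzyloxy)phenyl formate | O=COc1cccc(OCc2ccccc2)c1OCc1ccccc1 | intermediate |
| 13 | 2,3-bis(benzyloxy)phenol | Oc1cccc(OCc2ccccc2)c1OCc1ccccc1 | intermediate |
| 14 | (2R,3S)-2-{(R)-[2,3-bis(benzyloxy)phenoxy][3,4-bis(benzyloxy)phenyl]methyl}-3-[4-(benzyloxy)-2-iodo-3,5-bis(methoxymethoxy)phenyl]oxirane | C(c1ccccc1)Oc1cccc(O[C@H](c2ccc(OCc3ccccc3)c(OCc3ccccc3)c2)[C@@H]2O[C@H]2c2cc(OCOC)c(OCc3ccccc3)c(OCOC)c2I)c1OCc1ccccc1 | intermediate |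
| 15 | (2R,3R,4R)-7,8-bis(benzyloxy)-4-[4-(benzyloxy)-2-iodo-3,5-bis(methoxymethoxy)phenyl]-2-[3,4-bis(benzyloxy)phenyl]chroman-3-ol | Ic1c(OCOC)c(OCc2ccccc2)c(OCOC)cc1[C@H]1c2ccc(OCc3ccccc3)c(OCc3ccccc3)c2O[C@H](c2ccc(OCc3ccccc3)c(OCc3ccccc3)c2)[C@@H]1O | intermediate |
| 16 | (2R,3R,4R)-3,7,8-tris(benzyloxy)-4-[4-(benzyloxy)-2-iodo-3,5-bis(methoxymethoxy)phenyl]-2-[3,4-bis(benzyloxy)phenyl]chroman | Ic1c(OCOC)c(OCc2ccccc2)c(OCOC)cc1[C@H]1c2ccc(OCc3ccccc3)c(OCc3ccccc3)c2O[C@H](c2ccc(OCc3ccccc3)c(OCc3ccccc3)c2)[C@@H]1OCc1ccccc1 | intermediate |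
| 17 | 2-(benzyloxy)-4-iodo-5-{(2R,3R,4R)-3,7,8-tris(benzyloxy)-2-[3,4-bis(benzyloxy)phenyl]chroman-4-yl}benzene-1,3-diol | Ic1c(O)c(OCc2ccccc2)c(O)cc1[C@H]1c2ccc(OCc3ccccc3)c(OCc3ccccc3)c2O[C@H](c2ccc(OCc3ccccc3)c(OCc3ccccc3)c2)[C@@H]1OCc1ccccc1 | intermediate |
| 18 | 3,4-bis(benzyloxy)benzaldehyde | O=Cc1ccc(OCc2ccccc2)c(OCc2ccccc2)c1 | starting material |
| 19 | 4-ethynyl-1,2-bis(benzyloxy)benzene | C#Cc1ccc(OCc2ccccc2)c(OCc2ccccc2)c1 | intermediate |
| 20 | carbon monoxide | [C-]#[O+] | starting material |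
| 21 | o-hydroxyaryl alkynone: 1-[3-(benzyloxy)-2,4-dihydroxy-6-(flavan-4-yl)phenyl]-3-[3,4-bis(benzyloxy)phenyl]prop-2-yn-1-one, flavan (2R,3R,4S) | O=C(C#Cc1ccc(OCc2ccccc2)c(OCc2ccccc2)c1)c1c(O)c(OCc2ccccc2)c(O)cc1[C@H]1c2ccc(OCc3ccccc3)c(OCc3ccccc3)c2O[C@H](c2ccc(OCc3ccccc3)c(OCc3ccccc3)c2)[C@@H]1OCc1ccccc1 | intermediate |
| 22 | (E)-β-(diethylamino)enone, the Et2NH adduct of 21 | CCN(CC)/C(c1ccc(OCc2ccccc2)c(OCc2ccccc2)c1)=C/C(=O)c1c(O)c(OCc2ccccc2)c(O)cc1[C@H]1c2ccc(OCc3ccccc3)c(OCc3ccccc3)c2O[C@H](c2ccc(OCc3ccccc3)c(OCc3ccccc3)c2)[C@@H]1OCc1ccccc1 | intermediate |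
| 23 | 8-(benzyloxy)-2-[3,4-bis(benzyloxy)phenyl]-7-hydroxy-5-{(2R,3R,4S)-3,7,8-tris(benzyloxy)-2-[3,4-bis(benzyloxy)phenyl]chroman-4-yl}-4H-chromen-4-one | O=c1cc(-c2ccc(OCc3ccccc3)c(OCc3ccccc3)c2)oc2c(OCc3ccccc3)c(O)cc([C@H]3c4ccc(OCc5ccccc5)c(OCc5ccccc5)c4O[C@H](c4ccc(OCc5ccccc5)c(OCc5ccccc5)c4)[C@@H]3OCc3ccccc3)c12 | intermediate |
| 24 | 7,8-bis(benzyloxy)-2-[3,4-bis(benzyloxy)phenyl]-5-{(2R,3R,4S)-3,7,8-tris(benzyloxy)-2-[3,4-bis(benzyloxy)phenyl]chroman-4-yl}-4H-chromen-4-one | O=c1cc(-c2ccc(OCc3ccccc3)c(OCc3ccccc3)c2)oc2c(OCc3ccccc3)c(OCc3ccccc3)cc([C@H]3c4ccc(OCc5ccccc5)c(OCc5ccccc5)c4O[C@H](c4ccc(OCc5ccccc5)c(OCc5ccccc5)c4)[C@@H]3OCc3ccccc3)c12 | intermediate |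
| 25 | 3-lithio derivative of 24 | O=c1c([Li])c(-c2ccc(OCc3ccccc3)c(OCc3ccccc3)c2)oc2c(OCc3ccccc3)c(OCc3ccccc3)cc([C@H]3c4ccc(OCc5ccccc5)c(OCc5ccccc5)c4O[C@H](c4ccc(OCc5ccccc5)c(OCc5ccccc5)c4)[C@@H]3OCc3ccccc3)c12 | intermediate |
| 26 | dimethyl 3-boronate of 24 | O=c1c(B(OC)OC)c(-c2ccc(OCc3ccccc3)c(OCc3ccccc3)c2)oc2c(OCc3ccccc3)c(OCc3ccccc3)cc([C@H]3c4ccc(OCc5ccccc5)c(OCc5ccccc5)c4O[C@H](c4ccc(OCc5ccccc5)c(OCc5ccccc5)c4)[C@@H]3OCc3ccccc3)c12 | intermediate |
| 27 | 3-hydroxy derivative of 24 (flavonol nonabenzyl ether) | O=c1c(O)c(-c2ccc(OCc3ccccc3)c(OCc3ccccc3)c2)oc2c(OCc3ccccc3)c(OCc3ccccc3)cc([C@H]3c4ccc(OCc5ccccc5)c(OCc5ccccc5)c4O[C@H](c4ccc(OCc5ccccc5)c(OCc5ccccc5)c4)[C@@H]3OCc3ccccc3)c12 | intermediate |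
| 28 | 2-(3,4-dihydroxyphenyl)-5-[(2R,3R,4S)-2-(3,4-dihydroxyphenyl)-3,7,8-trihydroxychroman-4-yl]-3,7,8-trihydroxy-4H-chromen-4-one | O=c1c(O)c(-c2ccc(O)c(O)c2)oc2c(O)c(O)cc([C@H]3c4ccc(O)c(O)c4O[C@H](c4ccc(O)c(O)c4)[C@@H]3O)c12 | target |

**Step count**
- Total: 18 steps.
- Longest linear sequence: 14 steps (1, 2, 3, 5, 6, 7, 10, 11, 12, 13, 15, 16, 17, 18).

**Steps most likely to fail**

**Step 15.** Oxidative addition into a C–I bond flanked by a phenol(ate) and a secondary diarylmethyl-type group may be slow. Hydrodeiodination by the amine, capture of the aroylpalladium by Et2NH (aminocarbonylation), or CO-free alkynylation could then overtake the three-component path.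

The fallback sets out from 16 and 19 and returns at 23, and it builds the same alkynone without palladium or CO. Alkyne 19 is deprotonated (n-BuLi, THF, −78 °C) and formylated with DMF to give 3-[3,4-bis(benzyloxy)phenyl]propynal F1. Iodide 16 undergoes iodine–magnesium exchange (iPrMgCl·LiCl, THF, −20 °C), helped by the ortho MOM ether, to give the arylmagnesium chloride F2. F2 adds 1,2 to F1 to give the propargylic alcohol F3 as both carbinol epimers, which does not matter for the outcome. MnO2 (CH2Cl2, rt) oxidises F3 to the bis-MOM alkynone F4. Catalytic HCl in MeOH–THF frees the phenols to give 21, and Et2NH in DMF closes 21 through 22 to 23.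

**Step 11.** The ortho-iodine twists the attached ring out of conjugation with C4. Oxirane opening may therefore lag behind ionisation of the C2–O aryl ether, a 1,2-hydride shift (Meinwald rearrangement), or loss of the MOM groups.

The fallback sets out from 2 and returns at 17. It carries an iodine-free, locally symmetric ring through the ring closure and forms the C–I bond last. The sequence is:
- MOMCl and iPr2NEt convert 2 into 4-(benzyloxy)-3,5-bis(methoxymethoxy)benzaldehyde F5.
- Claisen–Schmidt condensation with 6 gives the iodine-free chalcone F6.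
- Juliá–Colonna epoxidation with poly-L-leucine gives the (αR,βS)-epoxy ketone F7.
- Zn(BH4)2 gives the anti-epoxy alcohol F8.
- Mitsunobu coupling with 13 gives the syn-aryloxy oxirane F9.
- Lewis acid closure of this unhindered aryloxirane, the substrate class on which the cyclisation is established, gives the iodine-free flavan-3-ol F10.
- NaH and BnBr give its 3-O-benzyl ether F11.
- Catalytic HCl in MeOH gives the flavan-4-yl resorcinol F12.
- One equivalent of NIS (MeCN, 0 °C) iodinates the only free-phenol ring. Its two open positions become identical on rotation about the C4–aryl bond, so the sole mono-iodide is 17.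

**Step 17.** The amide base may deprotonate elsewhere, for example at flavan C4–H lateral to the carbonyl, followed by E1cB loss of the 3-benzyloxy group. The 3-lithio species may also ring-open to the ynone phenoxide before it is borylated.

The fallback sets out from 24 and returns at 27, and it replaces the carbanion chemistry with an electrophilic oxidation. Dimethyldioxirane (acetone–CH2Cl2, 0 °C) epoxidises the C2=C3 bond to give the 2,3-epoxyflavanone F13 as a mixture of two diastereomers, which does not matter. Catalytic p-TsOH opens the oxirane at the O1- and aryl-stabilised C2, and loss of the C3 proton gives flavonol 27.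

**Further compounds**
F1 | step 15 | 3-[3,4-bis(benzyloxy)phenyl]prop-2-ynal | O=CC#Cc1ccc(OCc2ccccc2)c(OCc2ccccc2)c1
F2 | step 15 | arylmagnesium chloride from 16 (Mg in place of I, flavan geometry as in 16) | Cl[Mg]c1c(OCOC)c(OCc2ccccc2)c(OCOC)cc1[C@H]1c2ccc(OCc3ccccc3)c(OCc3ccccc3)c2O[C@H](c2ccc(OCc3ccccc3)c(OCc3ccccc3)c2)[C@@H]1OCc1ccccc1
F3 | step 15 | bis-MOM propargylic alcohol (both carbinol epimers) | OC(C#Cc1ccc(OCc2ccccc2)c(OCc2ccccc2)c1)c1c(OCOC)c(OCc2ccccc2)c(OCOC)cc1[C@H]1c2ccc(OCc3ccccc3)c(OCc3ccccc3)c2O[C@H](c2ccc(OCc3ccccc3)c(OCc3ccccc3)c2)[C@@H]1OCc1ccccc1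
F4 | step 15 | bis-MOM alkynone (bis-MOM ether of 21) | O=C(C#Cc1ccc(OCc2ccccc2)c(OCc2ccccc2)c1)c1c(OCOC)c(OCc2ccccc2)c(OCOC)cc1[C@H]1c2ccc(OCc3ccccc3)c(OCc3ccccc3)c2O[C@H](c2ccc(OCc3ccccc3)c(OCc3ccccc3)c2)[C@@H]1OCc1ccccc1
F5 | step 11 | 4-(benzyloxy)-3,5-bis(methoxymethoxy)benzaldehyde | O=Cc1cc(OCOC)c(OCc2ccccc2)c(OCOC)c1
F6 | step 11 | iodine-free (E)-chalcone | O=C(/C=C/c1cc(OCOC)c(OCc2ccccc2)c(OCOC)c1)c1ccc(OCc2ccccc2)c(OCc2ccccc2)c1
F7 | step 11 | iodine-free trans-(αR,βS)-epoxy ketone | O=C(c1ccc(OCc2ccccc2)c(OCc2ccccc2)c1)[C@@H]1O[C@H]1c1cc(OCOC)c(OCc2ccccc2)c(OCOC)c1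
F8 | step 11 | iodine-free anti-epoxy alcohol, (S)-carbinol | O[C@@H](c1ccc(OCc2ccccc2)c(OCc2ccccc2)c1)[C@@H]1O[C@H]1c1cc(OCOC)c(OCc2ccccc2)c(OCOC)c1
F9 | step 11 | iodine-free syn-aryloxy oxirane | C(c1ccccc1)Oc1cccc(O[C@H](c2ccc(OCc3ccccc3)c(OCc3ccccc3)c2)[C@@H]2O[C@H]2c2cc(OCOC)c(OCc3ccccc3)c(OCOC)c2)c1OCc1ccccc1
F10 | step 11 | iodine-free 2,3-cis-3,4-trans 4-arylflavan-3-ol | c1c(OCOC)c(OCc2ccccc2)c(OCOC)cc1[C@H]1c2ccc(OCc3ccccc3)c(OCc3ccccc3)c2O[C@H](c2ccc(OCc3ccccc3)c(OCc3ccccc3)c2)[C@@H]1O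
F11 | step 11 | 3-O-benzyl ether of F10 | c1c(OCOC)c(OCc2ccccc2)c(OCOC)cc1[C@H]1c2ccc(OCc3ccccc3)c(OCc3ccccc3)c2O[C@H](c2ccc(OCc3ccccc3)c(OCc3ccccc3)c2)[C@@H]1OCc1ccccc1
F12 | step 11 | flavan-4-yl resorcinol (17 without iodine) | c1c(O)c(OCc2ccccc2)c(O)cc1[C@H]1c2ccc(OCc3ccccc3)c(OCc3ccccc3)c2O[C@H](c2ccc(OCc3ccccc3)c(OCc3ccccc3)c2)[C@@H]1OCc1ccccc1
F13 | step 17 | 2,3-epoxyflavanone from 24 (two oxirane diastereomers) | O=C1C2OC2(c2ccc(OCc3ccccc3)c(OCc3ccccc3)c2)Oc2c(OCc3ccccc3)c(OCc3ccccc3)cc([C@H]3c4ccc(OCc5ccccc5)c(OCc5ccccc5)c4O[C@H](c4ccc(OCc5ccccc5)c(OCc5ccccc5)c4)[C@@H]3OCc3ccccc3)c12
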